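**Compound numbering used throughout:** 1–41 as defined in the steps and the compound list; 19, 26 and 3 are the three partners of the key step and 30 is its product. Atoms carry the flavan numbering of the target (unprimed = upper unit, primed = lower unit).

## The problem

The target is a biflavan. Its upper unit is a 2,3-cis-3,4-trans flavan-3-ol (C2 R, C3 R, C4 S) with a 7,8-dihydroxylated ring A and a catechol ring B. Its lower unit is an all-cis flavan-3,4-diol (C2′ R, C3′ R, C4′ R) with a 7′,8′-dihydroxylated ring A and a 4-hydroxyphenyl ring B. The two are joined by the C4–C6′ bond, so C4 is a methine flanked by two ortho-oxygenated arenes and by C3. This is the most crowded bond of the molecule, and it must form with unambiguous regiochemistry on both arenes (C4a above, C6′ and not C5′ below). The six stereocentres form two triads that are too far apart to steer each other. Within a triad the oxygenated middle carbon (C3, C3′) can steer its neighbours, whereas C4 and C4′ must be fixed in the bond-forming events that create them. Nine phenols (one catechol, two pyrogallol-type rings) oxidise readily and have to stay masked until the last step. The C4′ hydroxyl is benzylic, para to O7′ and ortho to O1′, so it ionises under acid and is exposed to hydrogenolysis; C2 and C2′ are benzylic ethers of electron-rich aryl groups. The enabling feature is that O7′ is ortho to C6′: a lower-unit salicylaldehyde (6′-CHO, O7′ acylated) can become an ortho-quinone methide whose exocyclic carbon is C4. Ring A (metalated at C4a) and C3 (a chiral glycolate enolate) can then be added as two successive nucleophiles under base only.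

## Retrosynthesis

**41 back to 39.** The nine benzyl C–O bonds and the one Si–O bond are cut. Benzyl ethers are chosen for all phenols and for O3 and O3′ because they fall under neutral hydrogen in the last step. O4′ carries the only silyl group, which fluoride removes from 39 (giving 40) before hydrogenolysis. A 3′,4′-acetonide would instead need acid at the very end, exactly where C4′ ionises, and a benzyl ether on O4′ would invite cleavage of the C4′–O bond. The forward steps must only spare the free benzylic C4′ hydroxyl of 40 during hydrogenolysis.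

**39 back to 36.** The O1–C2 bond and then the C2–H bond are cut. Closing the upper pyran by SN2 attack of O1 on C2 lets C2 come from ketone 36 by chelation-controlled reduction to the anti alcohol 37; inversion then gives the 2,3-cis ring. The neighbouring cut O1–C8a would need retention, the harder syn alcohol and a very hindered aryl electrophile. The precursor loses a ring and a stereocentre. The forward reaction must invert cleanly at an electron-rich benzylic carbinol, and O1 must be unmasked alone (allyl ether, cleaved in 37 to give 38) while O7′ stays benzylated.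

**36 back to 33 and 34.** The C2–aryl bond to ring B is cut: the Weinreb amide 33 accepts the aryllithium 35 made from bromide 34. This delivers ring B as a simple commercial aryl bromide and leaves C2 at the ketone level needed for the chelate reduction. The α-alkoxy centre C3 must not epimerise.

**33 back to 30.** The amide N–C2 bond and the O7′–benzyl bond are cut. The imide of 30 is hindered, but its neighbouring O7′ phenoxide can take the acyl group intramolecularly (lactone 31) and hand it to the magnesium amide of N,O-dimethylhydroxylamine, giving 32. Only then is O7′ benzylated (33), so that this phenol can never compete with O1 in the later ring closure.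

**30 back to 19, 26 and 3 (key disconnection).** C4–C4a and C3–C4 are cut together. The alternative of cutting C4–C6′ in the classical way (flavan-4-yl cation plus phenol) needs acid and leaves the regiochemistry on the lower ring to chance. Here ring A is the nucleophile, so the metal in 26 fixes its attachment point, the formyl group in 19 fixes C6′, and the auxiliary of 3 sets C3. The three pieces are of comparable size, and the lower unit is complete before the union. The forward reaction must generate the quinone methide from exactly one equivalent of 26 and capture it with the enolate of 3 on one face at C3 and one relative orientation at C4.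

**26 back to 20.** The C–Mg, C–Br and three O–C bonds are cut. The pattern "metal next to three consecutive oxygens" is reached from 2,3-dihydroxybenzaldehyde 20 by benzylation (21), Dakin oxidation (23), ortho-bromination (24), allylation (25) and magnesium insertion. Allyl is chosen for O1 rather than a fluoride-labile group because the O4′ silyl ether must outlast the unmasking of O1.

**19 back to 17.** The carbonate C–O bond and the C6′–CHO bond are cut. The only free position ortho to the O7′ phenol of 17 is C6′, so a magnesium-mediated formylation (18) and acylation with Boc2O are all that is needed.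

**17 back to 11 and 12.** The O1′–C2′ bond, the C2′–H bond and the C2′–aryl bond are cut, with the same logic as for the upper ring: Weinreb amide 11 plus aryllithium 13 (from 12) gives ketone 14, chelate reduction gives 15, deallylation gives 16, and Mitsunobu closure with inversion gives 17. Hydrogenation of a flavonol would deliver the all-cis diol only as a racemate and under conditions that strip benzyl and allyl ethers, so the lower unit is built open-chain from a single chiral reagent instead.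

**11 back to 3 and 7.** The C3′–C4′ bond is cut. An anti-selective aldol reaction of the same glycolyl imide 3 with aldehyde 7 sets C3′ and C4′ (adduct 9) in the erythro relationship that becomes 3′,4′-cis in the ring. Transamidation (10) and silylation complete the fragment. Aldehyde 7 comes from 2,3,4-trihydroxybenzaldehyde 4 by three graded etherifications (5, 6), and 3 comes from oxazolidinone 1 and acid chloride 2.

## Roads not taken

**Alternative 1:** The cut is O1′–C2′ and C3′–C4′ of the lower pyran. A chiral phosphoric acid would ionise the diallyl acetal A2 (upper flavan already attached to a lower ring A with free O1′) to an allyloxy ortho-quinone methide. Endo [4+2] addition of the (Z)-enol benzoate A3 would then give biflavan A1.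
- Merits: one step builds the lower heterocycle and all three of its stereocentres, and the all-cis pattern follows from the (Z)-alkene and the endo mode.
- Weak points: an enol ester is a poor 2π donor for such a cycloaddition. The catalyst has to override or match the stereocentres of the upper unit already present. The benzylic 4′-O-allyl bond of A1 can ionise again under the acid that forms it. The route also presupposes A2, so the crowded C4–C6′ bond still has to be made by other means.
- Comparison: for the lower ring this road is clearly shorter (one step against the eight operations from 7 to 17). The chosen plan sets against this that each of its centres arises from a reaction with a reliable model (auxiliary, chelate, SN2), and that its key step solves the interflavan bond, which Alternative 1 leaves open.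

**Alternative 2:** The cut is O1–C2. The O1 phenol of the cis-epoxide A5 would open the epoxide at benzylic C2 with inversion to give A4 with a free C3 hydroxyl.
- Merits: the closure is stereospecific, needs no phosphine or azo reagent and frees O3 directly. The pivalates on ring B damp ionisation at C2, so inversion should be cleaner than in a Mitsunobu reaction of an electron-rich carbinol.
- Weak points: A5 needs a (Z)-alkene next to the C4 methine and an epoxidation whose face is controlled by C4 alone. The 5-exo attack at C3 competes, and the same pivalates that stop ionisation also weaken the benzylic bias for the 6-endo mode. Pivalates also forbid an organolithium entry of ring B.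
- Comparison: the bond closed is the same as in step 25. Alternative 2 is better at the closure itself. The chosen plan is better at reaching the closure substrate, because C3 comes from the key step and C2 from a chelate reduction with no alkene geometry to control.

**Alternative 3:** The cut is O1–C8a. Pd(OAc)2 with 2-(di-tert-butylphosphino)-1,1′-binaphthyl and Cs2CO3 would couple the C2 hydroxyl of the triflate A7 with C8a to give A6.
- Merits: C2 is never touched, so there is no inversion to secure and no benzylic ionisation.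
- Weak points: the triflate is flanked by the C8 benzyloxy group and the C4 substituent. A secondary benzylic alkoxide on palladium is prone to β-hydride elimination. The route needs the syn alcohol, which is the harder epimer to obtain from an α-benzyloxy ketone. Its acetonide also calls for acid at the end.
- Comparison: step count is about equal. Alternative 3 is safer at C2 and weaker in the reduction and in the catalytic step, so the chosen plan keeps it as the fallback for step 25.

Key step: step 19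

Remark: the CIP descriptors at C3′ (while O4′ is silylated) and at C4 (while O7′ is benzylated) differ from those of the target through priority changes only; the geometry is that of the target throughout. Compounds 1, 2, 4, 12, 20 and 34 are taken to be purchasable.

## Steps

Step 1
Reactants: 1 (S)-4-benzyloxazolidin-2-one; 2 (benzyloxy)acetyl chloride
Product: 3 (S)-4-benzyl-3-[(benzyloxy)acetyl]oxazolidin-2-one
Conditions: n-BuLi, THF, −78 °C; then 2, −78 → 0 °C
Reagents that add atoms: none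
Why: N-acylation of the lithiated oxazolidinone by the acid chloride (standard imide formation); the auxiliary stereocentre is not involved.

Step 2
Reactants: 4 2,3,4-trihydroxybenzaldehyde
Product: 5 4-(allyloxy)-2,3-dihydroxybenzaldehyde
Conditions: allyl bromide (1.05 equiv), NaHCO3, NaI (cat.), DMF, 40 °C
Reagents that add atoms: allyl bromide, C=CCBr
Why: Williamson etherification; the 4-hydroxyl is para to the formyl group, the most acidic and not hydrogen-bonded, so it is alkylated first under weak base.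

Step 3
Reactants: 5 4-(allyloxy)-2,3-dihydroxybenzaldehyde
Product: 6 4-(allyloxy)-3-(benzyloxy)-2-hydroxybenzaldehyde
Conditions: BnBr (1.05 equiv), K2CO3 (1.1 equiv), acetone, rt → 40 °C
Reagents that add atoms: benzyl bromide, BrCc1ccccc1
Why: Williamson etherification; the 3-hydroxyl reacts in preference to the 2-hydroxyl, which is held in a hydrogen bond to the aldehyde.

Step 4
Reactants: 6 4-(allyloxy)-3-(benzyloxy)-2-hydroxybenzaldehyde
Product: 7 2,4-bis(allyloxy)-3-(benzyloxy)benzaldehyde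
Conditions: allyl bromide, K2CO3, DMF, 60 °C
Reagents that add atoms: allyl bromide, C=CCBr
Why: Williamson etherification of the remaining chelated phenol under more forcing conditions; O1′ and O7′ now carry the same removable group.

Step 5
Reactants: 3 (S)-4-benzyl-3-[(benzyloxy)acetyl]oxazolidin-2-one; 7 2,4-bis(allyloxy)-3-(benzyloxy)benzaldehyde
Product: 9 (S)-4-benzyl-3-{(2R,3R)-3-[2,4-bis(allyloxy)-3-(benzyloxy)phenyl]-2-(benzyloxy)-3-hydroxypropanoyl}oxazolidin-2-one (2,3-anti), via trimethylsilyl ether 8 (not isolated)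
Conditions: MgCl2 (20 mol %), Et3N, Me3SiCl, EtOAc, rt; then PPTS, MeOH, 0 °C
Reagents that add atoms: none
Why: Magnesium halide-catalysed direct anti-aldol reaction of a chiral N-acyloxazolidinone with a non-enolisable aromatic aldehyde; the chelated (Z)-magnesium enolate reacts on the face opposite the auxiliary benzyl group (C3′, R) through a boat-like transition state that gives the 3′,4′-anti adduct (C4′, R). Silyl trapping of the aldolate makes the addition irreversible, and mild methanolysis frees the carbinol.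

Step 6
Reactants: 9 (S)-4-benzyl-3-{(2R,3R)-3-[2,4-bis(allyloxy)-3-(benzyloxy)phenyl]-2-(benzyloxy)-3-hydroxypropanoyl}oxazolidin-2-one
Product: 10 (2R,3R)-3-[2,4-bis(allyloxy)-3-(benzyloxy)phenyl]-2-(benzyloxy)-3-hydroxy-N-methoxy-N-methylpropanamide
Conditions: MeNHOMe·HCl, AlMe3, CH2Cl2, −20 → 0 °C
Reagents that add atoms: N,O-dimethylhydroxylamine hydrochloride, CNOC.Cl
Why: Weinreb transamidation of a β-hydroxy imide with the aluminium amide; the β-aluminium alkoxide directs attack to the exocyclic carbonyl, the auxiliary is released intact, and neither stereocentre is touched.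

Step 7
Reactants: 10 (2R,3R)-3-[2,4-bis(allyloxy)-3-(benzyloxy)phenyl]-2-(benzyloxy)-3-hydroxy-N-methoxy-N-methylpropanamide
Product: 11 (2R,3R)-3-[2,4-bis(allyloxy)-3-(benzyloxy)phenyl]-2-(benzyloxy)-3-[(tert-butyldimethylsilyl)oxy]-N-methoxy-N-methylpropanamide
Conditions: TBSOTf, 2,6-lutidine, CH2Cl2, −78 → 0 °C
Reagents that add atoms: tert-butyldimethylsilyl trifluoromethanesulfonate, CC(C)(C)[Si](C)(C)OS(=O)(=O)C(F)(F)F
Why: Silylation of the secondary benzylic alcohol with a silyl triflate and a hindered base; the non-chelating silyl ether on O4′ leaves the α-benzyloxy group as the only chelating site for step 9.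

Step 8
Reactants: 11 (2R,3R)-3-[2,4-bis(allyloxy)-3-(benzyloxy)phenyl]-2-(benzyloxy)-3-[(tert-butyldimethylsilyl)oxy]-N-methoxy-N-methylpropanamide; 12 1-(benzyloxy)-4-bromobenzene
Product: 14 (2R,3R)-3-[2,4-bis(allyloxy)-3-(benzyloxy)phenyl]-2-(benzyloxy)-1-[4-(benzyloxy)phenyl]-3-[(tert-butyldimethylsilyl)oxy]propan-1-one, via aryllithium 13 (not isolated)
Conditions: 12, n-BuLi, THF, −78 °C; then 11, −78 → −30 °C; aq NH4Cl
Reagents that add atoms: none
Why: Bromine–lithium exchange followed by aryllithium addition to a Weinreb amide; the chelated tetrahedral intermediate stops the reaction at the ketone and protects the α-alkoxy centre from enolisation.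

Step 9
Reactants: 14 (2R,3R)-3-[2,4-bis(allyloxy)-3-(benzyloxy)phenyl]-2-(benzyloxy)-1-[4-(benzyloxy)phenyl]-3-[(tert-butyldimethylsilyl)oxy]propan-1-one
Product: 15 (1S,2S,3R)-3-[2,4-bis(allyloxy)-3-(benzyloxy)phenyl]-2-(benzyloxy)-1-[4-(benzyloxy)phenyl]-3-[(tert-butyldimethylsilyl)oxy]propan-1-ol (1,2-anti)
Conditions: Zn(BH4)2, Et2O, −30 → 0 °C
Reagents that add atoms: none
Why: Chelation-controlled ketone reduction (Cram chelate model); zinc bridges the carbonyl and the α-benzyloxy oxygen and hydride enters anti to the C4′-bearing substituent, giving the 1,2-anti alcohol (C2′, S).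

Step 10
Reactants: 15 (1S,2S,3R)-3-[2,4-bis(allyloxy)-3-(benzyloxy)phenyl]-2-(benzyloxy)-1-[4-(benzyloxy)phenyl]-3-[(tert-butyldimethylsilyl)oxy]propan-1-ol
Product: 16 (1S,2S,3R)-2-(benzyloxy)-3-[3-(benzyloxy)-2,4-dihydroxyphenyl]-1-[4-(benzyloxy)phenyl]-3-[(tert-butyldimethylsilyl)oxy]propan-1-ol
Conditions: Pd(PPh3)4 (5 mol %), morpholine, THF, rt
Reagents that add atoms: none
Why: Deallylation of both aryl allyl ethers by zerovalent palladium with π-allyl transfer to morpholine; benzyl and silyl ethers and the stereocentres are untouched.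

Step 11
Reactants: 16 (1S,2S,3R)-2-(benzyloxy)-3-[3-(benzyloxy)-2,4-dihydroxyphenyl]-1-[4-(benzyloxy)phenyl]-3-[(tert-butyldimethylsilyl)oxy]propan-1-ol
Product: 17 (2R,3S,4R)-3,8-bis(benzyloxy)-2-[4-(benzyloxy)phenyl]-4-[(tert-butyldimethylsilyl)oxy]-3,4-dihydro-2H-chromen-7-ol (2,3-cis-3,4-cis)
Conditions: PPh3, DIAD, THF (0.02 M), 0 °C → rt
Reagents that add atoms: none
Why: Intramolecular Mitsunobu etherification; O1′ displaces the activated C2′ hydroxyl with inversion (S to R), which turns the anti alcohol into the 2,3-cis flavan. Only O1′ can reach C2′ in a six-membered ring, so the free O7′ phenol does not interfere.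

Step 12
Reactants: 17 (2R,3S,4R)-3,8-bis(benzyloxy)-2-[4-(benzyloxy)phenyl]-4-[(tert-butyldimethylsilyl)oxy]-3,4-dihydro-2H-chromen-7-ol
Product: 18 (2R,3S,4R)-3,8-bis(benzyloxy)-2-[4-(benzyloxy)phenyl]-4-[(tert-butyldimethylsilyl)oxy]-7-hydroxy-3,4-dihydro-2H-chromene-6-carbaldehyde
Conditions: MgCl2, Et3N, (CH2O)n, THF, 65 °C
Reagents that add atoms: paraformaldehyde (formaldehyde), C=O
Why: Magnesium-mediated ortho-formylation of a phenol; the magnesium phenoxide delivers formaldehyde to the only free ortho position (C6′) and a second formaldehyde oxidises the benzylic alkoxide to the aldehyde. The carbon introduced here becomes C4 of the upper unit.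

Step 13
Reactants: 18 (2R,3S,4R)-3,8-bis(benzyloxy)-2-[4-(benzyloxy)phenyl]-4-[(tert-butyldimethylsilyl)oxy]-7-hydroxy-3,4-dihydro-2H-chromene-6-carbaldehyde
Product: 19 tert-butyl (2R,3S,4R)-3,8-bis(benzyloxy)-2-[4-(benzyloxy)phenyl]-4-[(tert-butyldimethylsilyl)oxy]-6-formyl-3,4-dihydro-2H-chromen-7-yl carbonate
Conditions: Boc2O, DMAP (cat.), i-Pr2NEt, CH2Cl2, 0 °C → rt
Reagents that add atoms: di-tert-butyl dicarbonate, CC(C)(C)OC(=O)OC(=O)OC(C)(C)C
Why: DMAP-catalysed O-acylation of the phenol with Boc2O; the O-Boc salicylaldehyde is the latent quinone methide.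

Step 14
Reactants: 20 2,3-dihydroxybenzaldehyde
Product: 21 2,3-bis(benzyloxy)benzaldehyde
Conditions: BnBr, K2CO3, DMF, 60 °C
Reagents that add atoms: benzyl bromide, BrCc1ccccc1
Why: Double Williamson etherification of the catechol.

Step 15
Reactants: 21 2,3-bis(benzyloxy)benzaldehyde
Product: 23 2,3-bis(benzyloxy)phenol, via aryl formate 22 (not isolated)
Conditions: mCPBA, CH2Cl2, 0 °C → rt; then K2CO3, MeOH, rt
Reagents that add atoms: 3-chloroperoxybenzoic acid, OOC(=O)c1cccc(Cl)c1
Why: Dakin-type Baeyer–Villiger oxidation; the electron-rich aryl group migrates to oxygen and the formate is cleaved by methanolysis, which turns the formyl carbon into the future O1.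

Step 16
Reactants: 23 2,3-bis(benzyloxy)phenol
Product: 24 2,3-bis(benzyloxy)-6-bromophenol
Conditions: NBS, i-Pr2NH (10 mol %), CH2Cl2, 0 °C
Reagents that add atoms: N-bromosuccinimide, O=C1CCC(=O)N1Br
Why: Amine-catalysed ortho-bromination of a phenol; C6 is ortho to the hydroxyl and para to the 3-benzyloxy group, so both directing effects and the hydrogen-bonded N-bromoamine point to the same carbon.

Step 17
Reactants: 24 2,3-bis(benzyloxy)-6-bromophenol
Product: 25 2-(allyloxy)-3,4-bis(benzyloxy)-1-bromobenzene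
Conditions: allyl bromide, K2CO3, DMF, rt
Reagents that add atoms: allyl bromide, C=CCBr
Why: Williamson etherification; the allyl ether on O1 survives organometallic, hydride and basic steps and is later removed without fluoride or acid.

Step 18
Reactants: 25 2-(allyloxy)-3,4-bis(benzyloxy)-1-bromobenzene
Product: 26 [2-(allyloxy)-3,4-bis(benzyloxy)phenyl]magnesium bromide (titrated THF solution)
Conditions: Mg turnings, LiCl, i-Bu2AlH (1 mol %), THF, 0 °C → rt
Reagents that add atoms: magnesium, [Mg]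
Why: Grignard formation by magnesium insertion into the aryl bromide; the metal marks C4a as the point of attachment of ring A.

Step 19
Reactants: 19 tert-butyl (2R,3S,4R)-3,8-bis(benzyloxy)-2-[4-(benzyloxy)phenyl]-4-[(tert-butyldimethylsilyl)oxy]-6-formyl-3,4-dihydro-2H-chromen-7-yl carbonate; 26 [2-(allyloxy)-3,4-bis(benzyloxy)phenyl]magnesium bromide; 3 (S)-4-benzyl-3-[(benzyloxy)acetyl]oxazolidin-2-one
Product: 30 (S)-4-benzyl-3-{(2R,3S)-3-[2-(allyloxy)-3,4-bis(benzyloxy)phenyl]-2-(benzyloxy)-3-[(2R,3S,4R)-3,8-bis(benzyloxy)-2-[4-(benzyloxy)phenyl]-4-[(tert-butyldimethylsilyl)oxy]-7-hydroxy-3,4-dihydro-2H-chromen-6-yl]propanoyl}oxazolidin-2-one, via sodium enolate 27 (not isolated), via magnesium alkoxide 28 (not isolated), via ortho-quinone methide 29 (not isolated)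
Conditions: 26 (1.05 equiv), THF, −78 °C; then 27 [3, NaN(SiMe3)2, THF, −78 °C] (1.5 equiv), −78 → −40 °C; AcOH, −78 °C
Reagents that add atoms: none
Why: Proposed new method: the aryl Grignard 26 adds to the aldehyde of 19, the bromomagnesium alkoxide 28 takes the Boc group from O7′, and the magnesium phenoxide then expels tert-butyl carbonate from the benzylic position to give the (E)-ortho-quinone methide 29, whose methide carbon is C4. The chelated sodium (Z)-enolate 27 then adds to C4 in a conjugate sense, and rearomatisation of the lower ring A drives the addition; C4–C4a and C3–C4 are formed and no ring closes. The closest known reaction type is the one-pot addition of an organomagnesium reagent to an O-Boc salicylaldehyde with capture of the ortho-quinone methide by a second carbon nucleophile, together with alkylations and conjugate additions of chiral imide enolates; new here is a glycolate imide enolate as the second nucleophile on an aryl-substituted methide. C3 (R) is controlled by the auxiliary, because the enolate reacts on the face opposite the benzyl group of the (S)-oxazolidinone, as in its alkylations. C4 is controlled by the relative approach of the two π-systems: a closed, sodium-bridged transition state between the (Z)-enolate and the (E)-methide gives the anti adduct, which is the 3,4-trans relationship of the target, and this must be verified and can be tuned through the counter-ion. The step needs chemoselectivity: one equivalent of 26 so that no second aryl group adds to 29, and enolate addition only after the aldehyde is consumed so that it does not attack the carbonate; the order of addition at −78 °C secures both, while regiochemistry is fixed by the magnesium on ring A and the formyl group on the lower ring. The cold acetic acid quench keeps the O7′ phenol from lactonising onto the imide, and any lactone formed is not lost because step 20 passes through it.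

Step 20
Reactants: 30 (S)-4-benzyl-3-{(2R,3S)-3-[2-(allyloxy)-3,4-bis(benzyloxy)phenyl]-2-(benzyloxy)-3-[(2R,3S,4R)-3,8-bis(benzyloxy)-2-[4-(benzyloxy)phenyl]-4-[(tert-butyldimethylsilyl)oxy]-7-hydroxy-3,4-dihydro-2H-chromen-6-yl]propanoyl}oxazolidin-2-one
Product: 32 (2R,3S)-3-[2-(allyloxy)-3,4-bis(benzyloxy)phenyl]-2-(benzyloxy)-3-[(2R,3S,4R)-3,8-bis(benzyloxy)-2-[4-(benzyloxy)phenyl]-4-[(tert-butyldimethylsilyl)oxy]-7-hydroxy-3,4-dihydro-2H-chromen-6-yl]-N-methoxy-N-methylpropanamide, via aryl lactone 31 (not isolated)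
Conditions: MeNHOMe·HCl, i-PrMgCl, THF, −20 → 0 °C
Reagents that add atoms: N,O-dimethylhydroxylamine hydrochloride, CNOC.Cl
Why: Neighbouring-group acyl transfer followed by Weinreb aminolysis of a lactone; the O7′ magnesium phenoxide attacks the exocyclic imide carbonyl (six-membered lactone 31, auxiliary released) and the chloromagnesium amide opens the aryl ester. This avoids endocyclic cleavage of the hindered imide, and C3 and C4 are untouched.

Step 21
Reactants: 32 (2R,3S)-3-[2-(allyloxy)-3,4-bis(benzyloxy)phenyl]-2-(benzyloxy)-3-[(2R,3S,4R)-3,8-bis(benzyloxy)-2-[4-(benzyloxy)phenyl]-4-[(tert-butyldimethylsilyl)oxy]-7-hydroxy-3,4-dihydro-2H-chromen-6-yl]-N-methoxy-N-methylpropanamide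
Product: 33 (2R,3R)-3-[2-(allyloxy)-3,4-bis(benzyloxy)phenyl]-2-(benzyloxy)-N-methoxy-N-methyl-3-[(2R,3S,4R)-3,7,8-tris(benzyloxy)-2-[4-(benzyloxy)phenyl]-4-[(tert-butyldimethylsilyl)oxy]-3,4-dihydro-2H-chromen-6-yl]propanamide
Conditions: BnBr, K2CO3, Bu4NI (cat.), DMF, rt → 40 °C
Reagents that add atoms: benzyl bromide, BrCc1ccccc1
Why: Williamson etherification of the hindered O7′ phenol; carbonate base does not enolise the α-alkoxy amide, and the amide nitrogen is too poor a leaving group for the lactone to re-form.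

Step 22
Reactants: 33 (2R,3R)-3-[2-(allyloxy)-3,4-bis(benzyloxy)phenyl]-2-(benzyloxy)-N-methoxy-N-methyl-3-[(2R,3S,4R)-3,7,8-tris(benzyloxy)-2-[4-(benzyloxy)phenyl]-4-[(tert-butyldimethylsilyl)oxy]-3,4-dihydro-2H-chromen-6-yl]propanamide; 34 1,2-bis(benzyloxy)-4-bromobenzene
Product: 36 (2R,3R)-3-[2-(allyloxy)-3,4-bis(benzyloxy)phenyl]-2-(benzyloxy)-1-[3,4-bis(benzyloxy)phenyl]-3-[(2R,3S,4R)-3,7,8-tris(benzyloxy)-2-[4-(benzyloxy)phenyl]-4-[(tert-butyldimethylsilyl)oxy]-3,4-dihydro-2H-chromen-6-yl]propan-1-one, via aryllithium 35 (not isolated)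
Conditions: 34, n-BuLi, THF, −78 °C; then 33, −78 → −20 °C; aq NH4Cl
Reagents that add atoms: none
Why: Bromine–lithium exchange and aryllithium addition to the Weinreb amide; the stable chelated adduct prevents over-addition and epimerisation at C3.

Step 23
Reactants: 36 (2R,3R)-3-[2-(allyloxy)-3,4-bis(benzyloxy)phenyl]-2-(benzyloxy)-1-[3,4-bis(benzyloxy)phenyl]-3-[(2R,3S,4R)-3,7,8-tris(benzyloxy)-2-[4-(benzyloxy)phenyl]-4-[(tert-butyldimethylsilyl)oxy]-3,4-dihydro-2H-chromen-6-yl]propan-1-one
Product: 37 (1S,2R,3R)-3-[2-(allyloxy)-3,4-bis(benzyloxy)phenyl]-2-(benzyloxy)-1-[3,4-bis(benzyloxy)phenyl]-3-[(2R,3S,4R)-3,7,8-tris(benzyloxy)-2-[4-(benzyloxy)phenyl]-4-[(tert-butyldimethylsilyl)oxy]-3,4-dihydro-2H-chromen-6-yl]propan-1-ol (1,2-anti)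
Conditions: Zn(BH4)2, Et2O/CH2Cl2, −30 → 0 °C
Reagents that add atoms: none
Why: Chelation-controlled reduction (Cram chelate model); zinc bridges the carbonyl and the C3 benzyloxy oxygen and hydride enters anti to the bulky C4 substituent, giving the anti alcohol (C2, S).

Step 24
Reactants: 37 (1S,2R,3R)-3-[2-(allyloxy)-3,4-bis(benzyloxy)phenyl]-2-(benzyloxy)-1-[3,4-bis(benzyloxy)phenyl]-3-[(2R,3S,4R)-3,7,8-tris(benzyloxy)-2-[4-(benzyloxy)phenyl]-4-[(tert-butyldimethylsilyl)oxy]-3,4-dihydro-2H-chromen-6-yl]propan-1-ol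
Product: 38 (1S,2R,3R)-2-(benzyloxy)-1-[3,4-bis(benzyloxy)phenyl]-3-[3,4-bis(benzyloxy)-2-hydroxyphenyl]-3-[(2R,3S,4R)-3,7,8-tris(benzyloxy)-2-[4-(benzyloxy)phenyl]-4-[(tert-butyldimethylsilyl)oxy]-3,4-dihydro-2H-chromen-6-yl]propan-1-ol
Conditions: Pd(PPh3)4 (5 mol %), morpholine, THF, rt
Reagents that add atoms: none
Why: Deallylation of the aryl allyl ether by zerovalent palladium; O1 is the only phenol set free, because O7′ was benzylated in step 21.

Step 25
Reactants: 38 (1S,2R,3R)-2-(benzyloxy)-1-[3,4-bis(benzyloxy)phenyl]-3-[3,4-bis(benzyloxy)-2-hydroxyphenyl]-3-[(2R,3S,4R)-3,7,8-tris(benzyloxy)-2-[4-(benzyloxy)phenyl]-4-[(tert-butyldimethylsilyl)oxy]-3,4-dihydro-2H-chromen-6-yl]propan-1-ol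
Product: 39 (2R,3R,4R)-3,7,8-tris(benzyloxy)-2-[3,4-bis(benzyloxy)phenyl]-4-[(2R,3S,4R)-3,7,8-tris(benzyloxy)-2-[4-(benzyloxy)phenyl]-4-[(tert-butyldimethylsilyl)oxy]-3,4-dihydro-2H-chromen-6-yl]-3,4-dihydro-2H-chromene (upper ring 2,3-cis-3,4-trans)
Conditions: PPh3, DIAD, THF (0.02 M), 0 °C → rt
Reagents that add atoms: none
Why: Intramolecular Mitsunobu etherification; O1 displaces the activated C2 hydroxyl with inversion (S to R), closing ring C of the upper unit as the 2,3-cis flavan, with C3 and C4 unchanged.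

Step 26
Reactants: 39 (2R,3R,4R)-3,7,8-tris(benzyloxy)-2-[3,4-bis(benzyloxy)phenyl]-4-[(2R,3S,4R)-3,7,8-tris(benzyloxy)-2-[4-(benzyloxy)phenyl]-4-[(tert-butyldimethylsilyl)oxy]-3,4-dihydro-2H-chromen-6-yl]-3,4-dihydro-2H-chromene
Product: 40 (2R,3R,4R)-3,7,8-tris(benzyloxy)-2-[4-(benzyloxy)phenyl]-6-[(2R,3R,4R)-3,7,8-tris(benzyloxy)-2-[3,4-bis(benzyloxy)phenyl]-3,4-dihydro-2H-chromen-4-yl]-3,4-dihydro-2H-chromen-4-ol
Conditions: Bu4NF, AcOH, THF, rt → 40 °C
Reagents that add atoms: none
Why: Fluoride-mediated desilylation under buffered conditions; no acid reaches the ionisable C4′ position and all phenols are still protected.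

Step 27
Reactants: 40 (2R,3R,4R)-3,7,8-tris(benzyloxy)-2-[4-(benzyloxy)phenyl]-6-[(2R,3R,4R)-3,7,8-tris(benzyloxy)-2-[3,4-bis(benzyloxy)phenyl]-3,4-dihydro-2H-chromen-4-yl]-3,4-dihydro-2H-chromen-4-ol
Product: 41 (2R,3R,4R)-6-[(2R,3R,4S)-2-(3,4-dihydroxyphenyl)-3,7,8-trihydroxy-3,4-dihydro-2H-chromen-4-yl]-2-(4-hydroxyphenyl)-3,4-dihydro-2H-chromene-3,4,7,8-tetrol
Conditions: H2 (1 atm), Pd(OH)2/C, THF/MeOH, rt; filtration and concentration under argon
Reagents that add atoms: none
Why: Hydrogenolysis of the nine benzyl ethers under neutral conditions; the free secondary C4′ hydroxyl is a poor leaving group without acid and should survive, and no stereocentre is touched.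

## Compound list

1 | (S)-4-benzyloxazolidin-2-one | O=C1N[C@@H](Cc2ccccc2)CO1 | starting material
2 | (benzyloxy)acetyl chloride | O=C(Cl)COCc1ccccc1 | starting material
3 | (S)-4-benzyl-3-[(benzyloxy)acetyl]oxazolidin-2-one | O=C(COCc1ccccc1)N1[C@@H](Cc2ccccc2)COC1=O | intermediate
4 | 2,3,4-trihydroxybenzaldehyde | O=Cc1ccc(O)c(O)c1O | starting material
5 | 4-(allyloxy)-2,3-dihydroxybenzaldehyde | O=Cc1ccc(OCC=C)c(O)c1O | intermediate
6 | 4-(allyloxy)-3-(benzyloxy)-2-hydroxybenzaldehyde | O=Cc1ccc(OCC=C)c(OCc2ccccc2)c1O | intermediate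
7 | 2,4-bis(allyloxy)-3-(benzyloxy)benzaldehyde | O=Cc1ccc(OCC=C)c(OCc2ccccc2)c1OCC=C | intermediate
8 | O-trimethylsilyl ether of the anti-aldol adduct 9, (2R,3R) | O=C([C@H](OCc1ccccc1)[C@H](O[Si](C)(C)C)c1ccc(OCC=C)c(OCc2ccccc2)c1OCC=C)N1[C@@H](Cc2ccccc2)COC1=O | intermediate (not isolated)
9 | (S)-4-benzyl-3-{(2R,3R)-3-[2,4-bis(allyloxy)-3-(benzyloxy)phenyl]-2-(benzyloxy)-3-hydroxypropanoyl}oxazolidin-2-one | O=C([C@H](OCc1ccccc1)[C@H](O)c1ccc(OCC=C)c(OCc2ccccc2)c1OCC=C)N1[C@@H](Cc2ccccc2)COC1=O | intermediate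
10 | (2R,3R)-3-[2,4-bis(allyloxy)-3-(benzyloxy)phenyl]-2-(benzyloxy)-3-hydroxy-N-methoxy-N-methylpropanamide | CON(C)C(=O)[C@H](OCc1ccccc1)[C@H](O)c1ccc(OCC=C)c(OCc2ccccc2)c1OCC=C | intermediate
11 | (2R,3R)-3-[2,4-bis(allyloxy)-3-(benzyloxy)phenyl]-2-(benzyloxy)-3-[(tert-butyldimethylsilyl)oxy]-N-methoxy-N-methylpropanamide | CON(C)C(=O)[C@H](OCc1ccccc1)[C@H](O[Si](C)(C)C(C)(C)C)c1ccc(OCC=C)c(OCc2ccccc2)c1OCC=C | intermediate
12 | 1-(benzyloxy)-4-bromobenzene | Brc1ccc(OCc2ccccc2)cc1 | starting material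
13 | [4-(benzyloxy)phenyl]lithium | [Li]c1ccc(OCc2ccccc2)cc1 | intermediate (not isolated)
14 | (2R,3R)-3-[2,4-bis(allyloxy)-3-(benzyloxy)phenyl]-2-(benzyloxy)-1-[4-(benzyloxy)phenyl]-3-[(tert-butyldimethylsilyl)oxy]propan-1-one | O=C(c1ccc(OCc2ccccc2)cc1)[C@H](OCc1ccccc1)[C@H](O[Si](C)(C)C(C)(C)C)c1ccc(OCC=C)c(OCc2ccccc2)c1OCC=C | intermediate
15 | (1S,2S,3R)-3-[2,4-bis(allyloxy)-3-(benzyloxy)phenyl]-2-(benzyloxy)-1-[4-(benzyloxy)phenyl]-3-[(tert-butyldimethylsilyl)oxy]propan-1-ol | O[C@@H](c1ccc(OCc2ccccc2)cc1)[C@H](OCc1ccccc1)[C@H](O[Si](C)(C)C(C)(C)C)c1ccc(OCC=C)c(OCc2ccccc2)c1OCC=C | intermediate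
16 | (1S,2S,3R)-2-(benzyloxy)-3-[3-(benzyloxy)-2,4-dihydroxyphenyl]-1-[4-(benzyloxy)phenyl]-3-[(tert-butyldimethylsilyl)oxy]propan-1-ol | O[C@@H](c1ccc(OCc2ccccc2)cc1)[C@H](OCc1ccccc1)[C@H](O[Si](C)(C)C(C)(C)C)c1ccc(O)c(OCc2ccccc2)c1O | intermediate
17 | (2R,3S,4R)-3,8-bis(benzyloxy)-2-[4-(benzyloxy)phenyl]-4-[(tert-butyldimethylsilyl)oxy]-3,4-dihydro-2H-chromen-7-ol (all-cis) | c5ccccc5COc1ccc([C@H]2Oc3c(ccc(O)c3OCc5ccccc5)[C@@H](O[Si](C)(C)C(C)(C)C)[C@H]2OCc5ccccc5)cc1 | intermediate
18 | (2R,3S,4R)-3,8-bis(benzyloxy)-2-[4-(benzyloxy)phenyl]-4-[(tert-butyldimethylsilyl)oxy]-7-hydroxy-3,4-dihydro-2H-chromene-6-carbaldehyde | c5ccccc5COc1ccc([C@H]2Oc3c(cc(C=O)c(O)c3OCc5ccccc5)[C@@H](O[Si](C)(C)C(C)(C)C)[C@H]2OCc5ccccc5)cc1 | intermediate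
19 | tert-butyl (2R,3S,4R)-3,8-bis(benzyloxy)-2-[4-(benzyloxy)phenyl]-4-[(tert-butyldimethylsilyl)oxy]-6-formyl-3,4-dihydro-2H-chromen-7-yl carbonate | c5ccccc5COc1ccc([C@H]2Oc3c(cc(C=O)c(OC(=O)OC(C)(C)C)c3OCc5ccccc5)[C@@H](O[Si](C)(C)C(C)(C)C)[C@H]2OCc5ccccc5)cc1 | intermediate
20 | 2,3-dihydroxybenzaldehyde | O=Cc1cccc(O)c1O | starting material
21 | 2,3-bis(benzyloxy)benzaldehyde | O=Cc1cccc(OCc2ccccc2)c1OCc1ccccc1 | intermediate
22 | 2,3-bis(benzyloxy)phenyl formate | O=COc1cccc(OCc2ccccc2)c1OCc1ccccc1 | intermediate (not isolated)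
23 | 2,3-bis(benzyloxy)phenol | Oc1cccc(OCc2ccccc2)c1OCc1ccccc1 | intermediate
24 | 2,3-bis(benzyloxy)-6-bromophenol | Oc1c(Br)ccc(OCc2ccccc2)c1OCc1ccccc1 | intermediate
25 | 2-(allyloxy)-3,4-bis(benzyloxy)-1-bromobenzene | C=CCOc1c(Br)ccc(OCc2ccccc2)c1OCc1ccccc1 | intermediate
26 | [2-(allyloxy)-3,4-bis(benzyloxy)phenyl]magnesium bromide | C=CCOc1c([Mg]Br)ccc(OCc2ccccc2)c1OCc1ccccc1 | intermediate
27 | sodium (Z)-2-(benzyloxy)-1-[(S)-4-benzyl-2-oxooxazolidin-3-yl]ethen-1-olate (sodium enolate of 3) | [Na+].[O-]/C(=C\OCc1ccccc1)N1[C@@H](Cc2ccccc2)COC1=O | intermediate (not isolated)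
28 | bromomagnesium alkoxide of the diarylmethanol from 19 and 26 (O7′ still Boc; carbinol configuration undefined) | c5ccccc5COc1ccc([C@H]2Oc3c(cc(C(O[Mg]Br)c6ccc(OCc5ccccc5)c(OCc5ccccc5)c6OCC=C)c(OC(=O)OC(C)(C)C)c3OCc5ccccc5)[C@@H](O[Si](C)(C)C(C)(C)C)[C@H]2OCc5ccccc5)cc1 | intermediate (not isolated)
29 | (E)-ortho-quinone methide of the lower ring A (C7′ carbonyl, exocyclic C6′=C4 carrying the ring A aryl group) | c5ccccc5COc1ccc([C@H]2OC3=C(OCc5ccccc5)C(=O)/C(=C/c6ccc(OCc5ccccc5)c(OCc5ccccc5)c6OCC=C)C=C3[C@@H](O[Si](C)(C)C(C)(C)C)[C@H]2OCc5ccccc5)cc1 | intermediate (not isolated)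
30 | (S)-4-benzyl-3-{(2R,3S)-3-[2-(allyloxy)-3,4-bis(benzyloxy)phenyl]-2-(benzyloxy)-3-[(2R,3S,4R)-3,8-bis(benzyloxy)-2-[4-(benzyloxy)phenyl]-4-[(tert-butyldimethylsilyl)oxy]-7-hydroxy-3,4-dihydro-2H-chromen-6-yl]propanoyl}oxazolidin-2-one | c5ccccc5COc1ccc([C@H]2Oc3c(cc([C@H]([C@@H](OCc5ccccc5)C(=O)N9[C@@H](Cc5ccccc5)COC9=O)c6ccc(OCc5ccccc5)c(OCc5ccccc5)c6OCC=C)c(O)c3OCc5ccccc5)[C@@H](O[Si](C)(C)C(C)(C)C)[C@H]2OCc5ccccc5)cc1 | intermediate
31 | six-membered aryl lactone between O7′ and C2 of 30 (3-benzyloxy-4-aryl-dihydrocoumarin fused to the lower ring A; C3, C4 and lower-unit configurations as in 30) | c5ccccc5COc1ccc([C@H]2Oc3c(cc([C@H]([C@@H](OCc5ccccc5)C8=O)c6ccc(OCc5ccccc5)c(OCc5ccccc5)c6OCC=C)c(O8)c3OCc5ccccc5)[C@@H](O[Si](C)(C)C(C)(C)C)[C@H]2OCc5ccccc5)cc1 | intermediate (not isolated)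
32 | (2R,3S)-3-[2-(allyloxy)-3,4-bis(benzyloxy)phenyl]-2-(benzyloxy)-3-[(2R,3S,4R)-3,8-bis(benzyloxy)-2-[4-(benzyloxy)phenyl]-4-[(tert-butyldimethylsilyl)oxy]-7-hydroxy-3,4-dihydro-2H-chromen-6-yl]-N-methoxy-N-methylpropanamide | c5ccccc5COc1ccc([C@H]2Oc3c(cc([C@H]([C@@H](OCc5ccccc5)C(=O)N(C)OC)c6ccc(OCc5ccccc5)c(OCc5ccccc5)c6OCC=C)c(O)c3OCc5ccccc5)[C@@H](O[Si](C)(C)C(C)(C)C)[C@H]2OCc5ccccc5)cc1 | intermediate
33 | (2R,3R)-3-[2-(allyloxy)-3,4-bis(benzyloxy)phenyl]-2-(benzyloxy)-N-methoxy-N-methyl-3-[(2R,3S,4R)-3,7,8-tris(benzyloxy)-2-[4-(benzyloxy)phenyl]-4-[(tert-butyldimethylsilyl)oxy]-3,4-dihydro-2H-chromen-6-yl]propanamide | c5ccccc5COc1ccc([C@H]2Oc3c(cc([C@H]([C@@H](OCc5ccccc5)C(=O)N(C)OC)c6ccc(OCc5ccccc5)c(OCc5ccccc5)c6OCC=C)c(OCc5ccccc5)c3OCc5ccccc5)[C@@H](O[Si](C)(C)C(C)(C)C)[C@H]2OCc5ccccc5)cc1 | intermediate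
34 | 1,2-bis(benzyloxy)-4-bromobenzene | Brc1ccc(OCc2ccccc2)c(OCc2ccccc2)c1 | starting material
35 | [3,4-bis(benzyloxy)phenyl]lithium | [Li]c1ccc(OCc2ccccc2)c(OCc2ccccc2)c1 | intermediate (not isolated)
36 | (2R,3R)-3-[2-(allyloxy)-3,4-bis(benzyloxy)phenyl]-2-(benzyloxy)-1-[3,4-bis(benzyloxy)phenyl]-3-[(2R,3S,4R)-3,7,8-tris(benzyloxy)-2-[4-(benzyloxy)phenyl]-4-[(tert-butyldimethylsilyl)oxy]-3,4-dihydro-2H-chromen-6-yl]propan-1-one | c5ccccc5COc1ccc([C@H]2Oc3c(cc([C@H]([C@@H](OCc5ccccc5)C(=O)c8ccc(OCc5ccccc5)c(OCc5ccccc5)c8)c6ccc(OCc5ccccc5)c(OCc5ccccc5)c6OCC=C)c(OCc5ccccc5)c3OCc5ccccc5)[C@@H](O[Si](C)(C)C(C)(C)C)[C@H]2OCc5ccccc5)cc1 | intermediate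
37 | (1S,2R,3R)-3-[2-(allyloxy)-3,4-bis(benzyloxy)phenyl]-2-(benzyloxy)-1-[3,4-bis(benzyloxy)phenyl]-3-[(2R,3S,4R)-3,7,8-tris(benzyloxy)-2-[4-(benzyloxy)phenyl]-4-[(tert-butyldimethylsilyl)oxy]-3,4-dihydro-2H-chromen-6-yl]propan-1-ol | c5ccccc5COc1ccc([C@H]2Oc3c(cc([C@H]([C@@H](OCc5ccccc5)[C@@H](O)c8ccc(OCc5ccccc5)c(OCc5ccccc5)c8)c6ccc(OCc5ccccc5)c(OCc5ccccc5)c6OCC=C)c(OCc5ccccc5)c3OCc5ccccc5)[C@@H](O[Si](C)(C)C(C)(C)C)[C@H]2OCc5ccccc5)cc1 | intermediate
38 | (1S,2R,3R)-2-(benzyloxy)-1-[3,4-bis(benzyloxy)phenyl]-3-[3,4-bis(benzyloxy)-2-hydroxyphenyl]-3-[(2R,3S,4R)-3,7,8-tris(benzyloxy)-2-[4-(benzyloxy)phenyl]-4-[(tert-butyldimethylsilyl)oxy]-3,4-dihydro-2H-chromen-6-yl]propan-1-ol | c5ccccc5COc1ccc([C@H]2Oc3c(cc([C@H]([C@@H](OCc5ccccc5)[C@@H](O)c8ccc(OCc5ccccc5)c(OCc5ccccc5)c8)c6ccc(OCc5ccccc5)c(OCc5ccccc5)c6O)c(OCc5ccccc5)c3OCc5ccccc5)[C@@H](O[Si](C)(C)C(C)(C)C)[C@H]2OCc5ccccc5)cc1 | intermediate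
39 | (2R,3R,4R)-3,7,8-tris(benzyloxy)-2-[3,4-bis(benzyloxy)phenyl]-4-[(2R,3S,4R)-3,7,8-tris(benzyloxy)-2-[4-(benzyloxy)phenyl]-4-[(tert-butyldimethylsilyl)oxy]-3,4-dihydro-2H-chromen-6-yl]-3,4-dihydro-2H-chromene | c5ccccc5COc1ccc([C@H]2Oc3c(cc([C@H]4c6ccc(OCc5ccccc5)c(OCc5ccccc5)c6O[C@H](c8ccc(OCc5ccccc5)c(OCc5ccccc5)c8)[C@@H]4OCc5ccccc5)c(OCc5ccccc5)c3OCc5ccccc5)[C@@H](O[Si](C)(C)C(C)(C)C)[C@H]2OCc5ccccc5)cc1 | intermediate
40 | (2R,3R,4R)-3,7,8-tris(benzyloxy)-2-[4-(benzyloxy)phenyl]-6-[(2R,3R,4R)-3,7,8-tris(benzyloxy)-2-[3,4-bis(benzyloxy)phenyl]-3,4-dihydro-2H-chromen-4-yl]-3,4-dihydro-2H-chromen-4-ol | c5ccccc5COc1ccc([C@H]2Oc3c(cc([C@H]4c6ccc(OCc5ccccc5)c(OCc5ccccc5)c6O[C@H](c8ccc(OCc5ccccc5)c(OCc5ccccc5)c8)[C@@H]4OCc5ccccc5)c(OCc5ccccc5)c3OCc5ccccc5)[C@@H](O)[C@H]2OCc5ccccc5)cc1 | intermediate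
41 | (2R,3R,4R)-6-[(2R,3R,4S)-2-(3,4-dihydroxyphenyl)-3,7,8-trihydroxy-3,4-dihydro-2H-chromen-4-yl]-2-(4-hydroxyphenyl)-3,4-dihydro-2H-chromene-3,4,7,8-tetrol | Oc1ccc([C@H]2Oc3c(cc([C@H]4c5ccc(O)c(O)c5O[C@H](c5ccc(O)c(O)c5)[C@@H]4O)c(O)c3O)[C@@H](O)[C@H]2O)cc1 | target

## Step count and least certain steps

Total: 27 steps. Longest linear sequence: 21 steps (4 to 41 through steps 2–13 and 19–27); steps 1 and 14–18 are side branches.

**Step 19 (key step).** The most likely failures are three:
- the sodium enolate acts on the carbonate or as a base before the quinone methide is available;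
- the hindered, aryl-substituted methide is consumed by dimerisation or by the slight excess of 26 before the C3–C4 bond forms;
- discrimination between closed and open transition states is poor, so C4 forms as a mixture.

The fallback uses known chemistry and sets out from 18. Addition of 26 (2.2 equiv, the first equivalent deprotonating the phenol) to the aldehyde gives the ortho-hydroxybenzhydrol F1 as a mixture of carbinol epimers. F1 is then added to the chlorotitanium enolate of 3 (TiCl4, i-Pr2NEt, CH2Cl2, −78 °C). The Lewis acid ionises the carbinol to the same quinone methide or diarylmethyl cation, which alkylates the unshielded face of the titanium enolate (SN1-type alkylation of titanium imide enolates). The route is rejoined at 30. C3 is again set by the auxiliary; C4 would have to be secured by chromatography if the cation shows little facial bias.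

**Step 5.** The aldol addition to an electron-rich, ortho-alkoxylated aldehyde is reversible, so conversion may stall. Competing chelation by the α-benzyloxy group may erode the anti preference. The fallback sets out from 7 and 2:
- 2 is converted with ethanethiol and Et3N into S-ethyl 2-(benzyloxy)ethanethioate F2;
- F2 is silylated (LiN(i-Pr)2, Me3SiCl) to the (Z)-ketene silyl thioacetal F3;
- a Mukaiyama aldol reaction of F3 with 7, promoted by divalent tin triflate Sn(OTf)2, a proline-derived chiral diamine (the enantiomer that gives the 2R,3R adduct) and Bu2Sn(OAc)2 in CH2Cl2 at −78 °C, gives the anti thioester S-ethyl (2R,3R)-3-[2,4-bis(allyloxy)-3-(benzyloxy)phenyl]-2-(benzyloxy)-3-hydroxypropanethioate F4;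
- aminolysis of F4 with MeNHOMe·HCl and AlMe3 rejoins the route at 10.

**Step 12.** Heating the magnesium phenoxide, which is para to the benzylic silyl ether, may cause loss of silanolate through a para-quinone methide. The hindered phenol may also formylate slowly. The fallback sets out from 17. NBS bromination at the only free ortho position gives the bromophenol (2R,3S,4R)-3,8-bis(benzyloxy)-2-[4-(benzyloxy)phenyl]-6-bromo-4-[(tert-butyldimethylsilyl)oxy]-3,4-dihydro-2H-chromen-7-ol F5. Deprotonation of F5 with NaH, bromine–lithium exchange with n-BuLi at −78 °C and quenching with DMF rejoin the route at 18.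

**Step 25 (the same concern applies to step 11).** The oxyphosphonium ion at an electron-rich benzylic carbon may ionise, which would cost the inversion (2,3-trans flavan) or lead to elimination. The fallback closes the other C–O bond with retention and sets out from 36:
- Felkin–Anh reduction with KBH(s-Bu)3 in THF at −78 °C gives the C2-epimeric (1R,2R,3R) alcohol F6;
- Pd(PPh3)4 and morpholine free the O1 phenol to give F7;
- PhNTf2 and K2CO3 convert the phenol selectively into the aryl triflate F8;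
- Pd(OAc)2, 2-(di-tert-butylphosphino)-1,1′-binaphthyl and Cs2CO3 in toluene at 70 °C form the O1–C8a bond with C2 untouched, rejoining the route at 39.

**Step 27.** Once O7′ is unmasked, the para-hydroxybenzylic C4′–O bond may be hydrogenolysed. Nine ethers may also cleave unevenly. The fallback sets out from 39 and reverses the order of the last two steps. Hydrogenolysis (H2, Pd(OH)2/C, THF/MeOH) with the silyl ether still in place gives the 4′-O-silyl polyphenol F9, in which the silyl group shields C4′. Desilylation of F9 with HF·pyridine buffered with pyridine in THF at 0 °C gives 41.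

## Further compounds

F1 | step 19 | ortho-hydroxybenzhydrol: (2R,3S,4R)-6-{[2-(allyloxy)-3,4-bis(benzyloxy)phenyl](hydroxy)methyl}-3,8-bis(benzyloxy)-2-[4-(benzyloxy)phenyl]-4-[(tert-butyldimethylsilyl)oxy]-3,4-dihydro-2H-chromen-7-ol (carbinol epimers) | c5ccccc5COc1ccc([C@H]2Oc3c(cc(C(O)c6ccc(OCc5ccccc5)c(OCc5ccccc5)c6OCC=C)c(O)c3OCc5ccccc5)[C@@H](O[Si](C)(C)C(C)(C)C)[C@H]2OCc5ccccc5)cc1
F2 | step 5 | S-ethyl 2-(benzyloxy)ethanethioate | CCSC(=O)COCc1ccccc1
F3 | step 5 | (Z)-2-(benzyloxy)-1-(ethylsulfanyl)-1-[(trimethylsilyl)oxy]ethene | CCS/C(O[Si](C)(C)C)=C\OCc1ccccc1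
F4 | step 5 | S-ethyl (2R,3R)-3-[2,4-bis(allyloxy)-3-(benzyloxy)phenyl]-2-(benzyloxy)-3-hydroxypropanethioate | CCSC(=O)[C@H](OCc1ccccc1)[C@H](O)c1ccc(OCC=C)c(OCc2ccccc2)c1OCC=C
F5 | step 12 | (2R,3S,4R)-3,8-bis(benzyloxy)-2-[4-(benzyloxy)phenyl]-6-bromo-4-[(tert-butyldimethylsilyl)oxy]-3,4-dihydro-2H-chromen-7-ol | c5ccccc5COc1ccc([C@H]2Oc3c(cc(Br)c(O)c3OCc5ccccc5)[C@@H](O[Si](C)(C)C(C)(C)C)[C@H]2OCc5ccccc5)cc1
F6 | step 25 | (1R,2R,3R)-3-[2-(allyloxy)-3,4-bis(benzyloxy)phenyl]-2-(benzyloxy)-1-[3,4-bis(benzyloxy)phenyl]-3-[(2R,3S,4R)-3,7,8-tris(benzyloxy)-2-[4-(benzyloxy)phenyl]-4-[(tert-butyldimethylsilyl)oxy]-3,4-dihydro-2H-chromen-6-yl]propan-1-ol (C2 epimer of 37) | c5ccccc5COc1ccc([C@H]2Oc3c(cc([C@H]([C@@H](OCc5ccccc5)[C@H](O)c8ccc(OCc5ccccc5)c(OCc5ccccc5)c8)c6ccc(OCc5ccccc5)c(OCc5ccccc5)c6OCC=C)c(OCc5ccccc5)c3OCc5ccccc5)[C@@H](O[Si](C)(C)C(C)(C)C)[C@H]2OCc5ccccc5)cc1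
F7 | step 25 | O1 phenol of F6 (C2 epimer of 38) | c5ccccc5COc1ccc([C@H]2Oc3c(cc([C@H]([C@@H](OCc5ccccc5)[C@H](O)c8ccc(OCc5ccccc5)c(OCc5ccccc5)c8)c6ccc(OCc5ccccc5)c(OCc5ccccc5)c6O)c(OCc5ccccc5)c3OCc5ccccc5)[C@@H](O[Si](C)(C)C(C)(C)C)[C@H]2OCc5ccccc5)cc1
F8 | step 25 | C8a aryl trifluoromethanesulfonate of F7 | c5ccccc5COc1ccc([C@H]2Oc3c(cc([C@H]([C@@H](OCc5ccccc5)[C@H](O)c8ccc(OCc5ccccc5)c(OCc5ccccc5)c8)c6ccc(OCc5ccccc5)c(OCc5ccccc5)c6OS(=O)(=O)C(F)(F)F)c(OCc5ccccc5)c3OCc5ccccc5)[C@@H](O[Si](C)(C)C(C)(C)C)[C@H]2OCc5ccccc5)cc1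
F9 | step 27 | 4′-O-(tert-butyldimethylsilyl) ether of 41 (all phenols and O3, O3′ free) | Oc1ccc([C@H]2Oc3c(cc([C@H]4c5ccc(O)c(O)c5O[C@H](c5ccc(O)c(O)c5)[C@@H]4O)c(O)c3O)[C@@H](O[Si](C)(C)C(C)(C)C)[C@H]2O)cc1
A1 | alternative 1 | all-cis 4′-O-allyl 3′-O-benzoyl octa-O-benzyl biflavan | c5ccccc5COc1ccc([C@H]2Oc3c(cc([C@H]4c6ccc(OCc5ccccc5)c(OCc5ccccc5)c6O[C@H](c8ccc(OCc5ccccc5)c(OCc5ccccc5)c8)[C@@H]4OCc5ccccc5)c(OCc5ccccc5)c3OCc5ccccc5)[C@@H](OCC=C)[C@H]2OC(=O)c5ccccc5)cc1
A2 | alternative 1 | diallyl acetal of the lower ring A salicylaldehyde carrying the penta-O-benzyl upper flavan at C6′ (free O1′) | C=CCOC(OCC=C)c1cc([C@H]4c6ccc(OCc5ccccc5)c(OCc5ccccc5)c6O[C@H](c8ccc(OCc5ccccc5)c(OCc5ccccc5)c8)[C@@H]4OCc5ccccc5)c(OCc5ccccc5)c(OCc5ccccc5)c1O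
A3 | alternative 1 | (Z)-2-[4-(benzyloxy)phenyl]ethenyl benzoate | O=C(O/C=C\c1ccc(OCc2ccccc2)cc1)c1ccccc1
A4 | alternative 2 | protected biflavan with free C3 hydroxyl, ring B dipivalate and lower 3′,4′-acetonide | c5ccccc5COc1ccc([C@H]2Oc3c(cc([C@H]4c6ccc(OCc5ccccc5)c(OCc5ccccc5)c6O[C@H](c8ccc(OC(=O)C(C)(C)C)c(OC(=O)C(C)(C)C)c8)[C@@H]4O)c(OCc5ccccc5)c3OCc5ccccc5)[C@H]7OC(C)(C)O[C@@H]27)cc1
A5 | alternative 2 | open-chain cis-2,3-epoxide with free O1 phenol, ring B dipivalate and lower 3′,4′-acetonide | c5ccccc5COc1ccc([C@H]2Oc3c(cc([C@H]([C@H]9O[C@H]9c8ccc(OC(=O)C(C)(C)C)c(OC(=O)C(C)(C)C)c8)c6ccc(OCc5ccccc5)c(OCc5ccccc5)c6O)c(OCc5ccccc5)c3OCc5ccccc5)[C@H]7OC(C)(C)O[C@@H]27)cc1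
A6 | alternative 3 | octa-O-benzyl biflavan 3′,4′-acetonide | c5ccccc5COc1ccc([C@H]2Oc3c(cc([C@H]4c6ccc(OCc5ccccc5)c(OCc5ccccc5)c6O[C@H](c8ccc(OCc5ccccc5)c(OCc5ccccc5)c8)[C@@H]4OCc5ccccc5)c(OCc5ccccc5)c3OCc5ccccc5)[C@H]7OC(C)(C)O[C@@H]27)cc1
A7 | alternative 3 | open-chain C2 alcohol with C8a aryl trifluoromethanesulfonate and lower 3′,4′-acetonide | c5ccccc5COc1ccc([C@H]2Oc3c(cc([C@H]([C@@H](OCc5ccccc5)[C@H](O)c8ccc(OCc5ccccc5)c(OCc5ccccc5)c8)c6ccc(OCc5ccccc5)c(OCc5ccccc5)c6OS(=O)(=O)C(F)(F)F)c(OCc5ccccc5)c3OCc5ccccc5)[C@H]7OC(C)(C)O[C@@H]27)cc1
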